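The L fed in is conserved: in the alpha run, as long as L goes to G and Z and nowhere else, the fed fraction less L and G must equal Z, whatever the rates.

| setting | alpha | Tuesday's | Saturday's | Friday's | Sunday's | Monday's |
|---|---|---|---|---|---|---|
| L | 0.20 M (fed, over 12 min) | 0.20 M (fed, over 12 min) | 0.20 M (fed, over 12 min) | 0.20 M (fed, over 12 min) | 0.20 M (fed, over 12 min) | 0.20 M (fed, over 12 min) |
| D | 0.53 equiv | 1.05 equiv | 1.05 equiv | 1.05 equiv | 1.05 equiv | 1.05 equiv |
| temperature | 25 °C | 5 °C | 45 °C | 25 °C | −5 °C | −15 °C |
| remark | run made earlier |  |  |  |  |  |
| time |  | 20 min | 20 min | 20 min | 20 min | 20 min |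
| volume of the second phase over the first |  | 0.25 | 0.25 | 0.25 | 0.25 | 0.25 |

alpha run (percent of the L charged)

| time / min | G / % | Z / % | L / % |
|---|---|---|---|
| 1.00 | 0.4 | 0 | 8.0 |
| 2.00 | 6.0 | 0 | 11.8 |
| 3.00 | 9.0 | 0 | 16.0 |
| 4.00 | 11.9 | 0 | 18.5 |

(each reading ± 1 percentage point)

- the flasks put in order of share of G in all that became G or Z, best first, at 20 min (Tuesday's / Saturday's / Friday's / Sunday's / Monday's)
- the share of G in all that became G or Z of the flask you put first, at 20 min
- the share of G in all that became G or Z of the flask you put last, at 20 min

- in the second phase: D; everything else is in the first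
- charges count per volume of the first phase; a concentration in a rate is the amount of a species over the volume of its own phase; every rate counts per litre of the first phase
- what was read earlier has a scatter of 1 percentage point, one standard deviation
- the earlier runs hold the two phases in the same ratio of volumes as the flask asked about
- the earlier runs do not show what temperature does; that part of a forecast is a guess
- percentages count the whole charge, also what has not yet gone in

So I had Z two ways in the alpha run: as read, and as the gap of that balance. At 3.00 min they agreed, with 25.0 % fed, 25.0 % found as L and G, and Z read as 0 %. At 4.00 min they parted, with a gap of 2.9 percentage points against a reading of 0 %. But the gap is a difference of readings, each with a scatter of 1 point, and at 2.00 min it stood at −1.1 points, which no real Z can be. The gap was the one that cheated, so I kept the reading and took Z at 4.00 min to be within about 1 point.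

Then I followed one unit of reagent, assuming that it meets L and gives G, or meets G and gives Z. Summed over the readings, G read 0.474 of L. Z at 4.00 min is then roughly G times that figure times the fork ratio, the reagent's preference for G over L at equal amounts (the selectivity factor), so with Z taken at 1 point that ratio read below about 0.177, an estimate that carries the scatter. The reagent then goes to L over G by odds of L divided by the fork ratio times G. At equal L and G, that estimate sends about 84.9 % or more of it to G, and at a fixed fork ratio that share falls as G overtakes L. Temperature stayed a guess.

The forecast gave Monday's > Sunday's > Tuesday's > Friday's > Saturday's, with 97 % (92 % to 99.5 %) for the first and 86 % (70 % to 95 %) for the last, noting: “Cold flasks also convert less, so they make less Z”.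

The flasks gave Monday's > Sunday's > Tuesday's > Friday's > Saturday's, with Monday's at 96.6 % and Saturday's at 76.5 %. The order held, and Saturday's lay 9.5 points below the forecast's figure.

    L + J → G (k = 0.750 M⁻¹ s⁻¹, Ea = 53.0 kJ mol⁻¹)
    J + G → Z (k = 0.0770 M⁻¹ s⁻¹, Ea = 55.0 kJ mol⁻¹)
    J ⇌ D, rate k3*([J] - [D]/K3) per volume of the first phase (partition coefficient = 13.0, kL = 0.00700 s⁻¹)
    (constants at 25 °C)

On Saturday's at 10.0 min, with G at 42.5 % and L at 26.5 %, the fork ratio, carried from 25 °C as a guess, gave odds for L of about 3.52 or more. Earlier in Saturday's, at 5.57 min, J, the reagent in the first phase, went to G 3.5 times as fast as to Z, a 77.8 % share for G at that moment.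

The neighbour, Saturday's flask at 20 °C, held G at 66.0 % and L at 22.1 % at 20.0 min, so the fork ratio, again carried as a guess, gave odds for L of about 1.88 or more at that moment, or about 65.3 % or more of the reagent then used going to G. The computed share of G in all that had become G or Z by then, which counts the whole run and not that moment, was 84.7 %.

Readings and results were generated by integration for an exercise; scatter was added.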